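## The problem

Dicitrinone G (32) is an unsymmetrical dimer. A citrinin-type quinone methide (carbocycle A and pyran B; C1, O2, C3, C4, C4a, C5–C8, C8a) and a 6,8-dihydroxy-3,4-dihydroisocoumarin (arene C and lactone D, primed numbers) are joined by one methylene group between C7 and C7'. Both bridge-bearing carbons lie between two oxygenated arene carbons, so a late methylenation of two finished resorcinol units would have to tell two almost equally nucleophilic sites apart and would give both symmetrical dimers beside the cross product. The four stereocentres are two identical trans-(3R,4S) methyl pairs, too far apart to influence each other. Each pair must be made on its own, but inside a pair one centre can set the other, by 1,2-induction from the carbinol carbon or by a stereospecific epoxide opening. The carbinol carbon is part of a threo-3-arylbutan-2-ol, where ionisation risks scrambling through a symmetrical arene-bridged cation, and the benzylic centre becomes epimerisable whenever it is alpha to a carbonyl group. The quinone methide (a vinylogous acid, easily reduced and attacked by nucleophiles), the lactone (not compatible with lithium or magnesium carbon nucleophiles) and the free resorcinols limit what can be done late. The enabling feature is ring A: its substituents run C4a alkyl, C5 methyl, C6 oxygen, C7 CH2, C8 oxygen, C8a one-carbon unit. That is exactly the pattern written by a vinylketene (C4a, C5, ketene carbon C6, ketene CH C8a) and a 1-alkoxyalkyne (C7, C8), so the bridge can enter as the alkyne substituent instead of being attached to a finished arene.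

## Retrosynthesis

32 to 31. The one-carbon unit C1 is removed (bonds C1–C8a and C1–O2). The quinone methide is the most fragile part of the target and is therefore made last. Carrying C1 earlier at the ester level would later demand a reduction next to the ring D lactone. Pentaol 31 has one free arene position in the whole molecule (C8a), so the forward formylation has no regiochemical choice; it must only leave the two carbinol-derived pairs alone.

31 to 30. Five oxygen–protecting-group bonds are cut in one operation (one silyl, one ethyl, two methyl ethers). Compound 30 is robust towards everything that precedes it. The forward dealkylation must not ionise the C3–O bond.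

30 to 10 and 26. Ring A is opened at C6–C7, C8–C8a and C5–C6. The neighbouring cuts at the bridge (C7–CH2 or CH2–C7' by Friedel–Crafts methylenation, or a cross-coupling of a hexasubstituted ring A metal species) all require ring A to be made first and then raise the regiochemical and homodimer problems described above. The benzannulation builds ring A and attaches the bridge in one step. It leaves a nine-carbon diazoketone 10 with one stereo pair and an ynol ether 26 with the other. The forward step needs a regiospecific [2+2] addition, tolerance of the lactone, and no erosion of the pair next to the ketene.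

26 to 22 and 23. The CH2–C(sp) bond is cut. A zinc acetylide under palladium catalysis is chosen over direct alkylation of the lithium acetylide, which would add to the lactone. Benzyl bromide 22 and commercial ethoxyethyne 23 result.

22 to 21. The C7'–CH2Br bond is cut. C7' is the only unsubstituted arene carbon of 21, so an electrophilic bromomethylation needs no regiocontrol.

21 to 20 to 18. The lactone carbonyl is traced to a benzylic ether (isochroman 20), and the C1'–C8a' and C1'–O2' bonds to an oxa-Pictet–Spengler closure of alcohol 18. The tether decides between the two free arene positions of 18; an intermolecular bromination followed by carbonylation would rely on a less certain regioselectivity.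

18 to 17 to 16 to 13 and 14. The aryl–C4' bond is cut to an aryl Grignard reagent and an epoxide. The meso cis isomer of 14 would give the threo relationship directly, but only as a racemate. The C2-symmetric trans epoxide 14 gives one enantiopure erythro alcohol 16, and one Mitsunobu inversion (via 17) corrects C3'.

13 to 12 to 11. The C5' methyl group is traced to a formyl group, introduced into commercial 11 by Vilsmeier formylation, which places it ortho to bromine as required.

10 to 8. The diazo group is removed; a diazo transfer to the methyl ketone 8 avoids an unsaturated acid chloride, whose C=C bond is open to dipolar cycloaddition.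

8 to 6 to 5 to 4. The ethylidene C=C bond is cut by a retro-aldol condensation (6), and the C4 methyl bond by a retro-conjugate addition (5 from 4). An enol triflate and carbonylation route to the same alkene was set aside: kinetic enolisation of branched ethyl ketones favours the enolate geometry that ends with the methyl group cis to the acyl group. The aldol condensation gives the thermodynamic E isomer. The conjugate addition sets C4 and at the same time delivers the enol ether regiospecifically at C3.

4 to 3 to 2 to 1. The C3=C4 bond is cut by a Wittig disconnection to the lactaldehyde 3, which comes from methyl (R)-lactate 1 through silyl ether 2. The only purchased stereocentre of this half is C5 (the future C3).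

## Roads not taken

Alternative 1: Ring C is cut at C4a'–C8a' and unrolled into a polyketide chain. In the forward direction the diketo-dioxinone A1 is heated, the acylketene is trapped as the methyl ester, and mild base closes ring C by aldol addition and dehydration to give resorcylate A2.
- Merits: the aromatisation is mild and biomimetic, every substituent of ring C is placed by connectivity, and ring D follows by simple lactonisation. In the gentleness of the ring-forming step this road is better than the chosen one, which needs light, heat and a sensitive ynol ether.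
- Weak points: A1 already contains ring A, so ring A and its stereo pair must still be made by an arylation route. A1 needs two regiocontrolled C-functionalisations of a polyketo chain (benzyl at C7', methyl at C5'). The C4' stereocentre sits alpha to the C4a' ketone during a base-mediated step.
- Comparison: the chosen plan never places a stereocentre alpha to a carbonyl group, and it builds the arene that carries the harder stereochemical problem.

Alternative 2: Ring A is cut at C4a–C8a and C7–C8. Dimethyl malonate A4 adds to enone A3 and the methyl ketone enolate closes on a malonate ester to give cyclohexanedione A5.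
- Merits: the chemistry is cheap and scalable, and C7 of A5 is the doubly activated carbon between two carbonyl groups. Its alkylation with benzyl bromide 22 would join the halves without any regiochemical question, which is as good as or better than the chosen union through ynol ether 26.
- Weak points: after the key step ring A still lacks the C5 methyl group, which would have to go onto a carbon activated by one carbonyl only. The ring must be dehydrogenated to the arene. C1 arrives as an ester and would have to be reduced to the aldehyde level in the presence of the ring D lactone.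
- Comparison: the chosen plan delivers ring A aromatic, fully substituted and with C8a free, two steps from the target, and accepts a more delicate coupling partner in return.

Alternative 3: Ring D is cut at C1'–O2'/O2'–C3'. A Baeyer–Villiger monooxygenase would insert oxygen between the carbonyl carbon and the methyl-bearing alpha carbon of indanone A6 to give lactone A7, which is identical with 21.
- Merits: the trans pair of A6 sits on a rigid ring next to a ketone and could be equilibrated, the migration retains configuration, and an enzyme could resolve a racemate. On paper this could match or beat steps 10 to 14 in step count.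
- Weak points: chemical Baeyer–Villiger oxidation of electron-rich 1-indanones favours aryl migration, so the wanted alkyl migration depends on an enzyme whose acceptance of a tetrasubstituted dimethoxyindanone is unknown. The road also addresses ring D only, leaving ring A and the union open.
- Comparison: the chosen plan reaches 21 by classical steps whose regiochemistry is fixed by a tether and whose absolute configuration comes from an enantiopure epoxide.

Key step: step 17

Assumption: the name is taken to mean the drawn tautomer with the (3R,4S,3'R,4'S) configuration, and methyl (R)-lactate and (2S,3S)-2,3-epoxybutane are treated as commercial enantiopure materials.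

## Route

Step 1
Reactants: 1 methyl (2R)-2-hydroxypropanoate (methyl (R)-lactate)
Product: 2 methyl (2R)-2-[(tert-butyldimethylsilyl)oxy]propanoate
Conditions: TBSCl, imidazole, DMF, 0 °C to rt
Reagents that add atoms: tert-butyl(chloro)dimethylsilane, CC(C)(C)[Si](C)(C)Cl
Why: Imidazole-promoted silylation of a secondary alcohol; the bulky, non-chelating silyl ether later acts as the large group in the conjugate addition, and the stereocentre is not touched.

Step 2
Reactants: 2 methyl (2R)-2-[(tert-butyldimethylsilyl)oxy]propanoate
Product: 3 (2R)-2-[(tert-butyldimethylsilyl)oxy]propanal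
Conditions: i-Bu2AlH, CH2Cl2, −78 °C; Rochelle salt work-up
Reagents that add atoms: none
Why: Partial ester reduction through the aluminium hemiacetal, which is stable at −78 °C for alpha-silyloxy esters; the aldehyde should be used at once to avoid racemisation.

Step 3
Reactants: 3 (2R)-2-[(tert-butyldimethylsilyl)oxy]propanal
Product: 4 (3E,5R)-5-[(tert-butyldimethylsilyl)oxy]hex-3-en-2-one
Conditions: Ph3P=CHC(O)CH3, CH2Cl2, rt
Reagents that add atoms: 1-(triphenyl-λ5-phosphanylidene)propan-2-one, CC(=O)C=P(c1ccccc1)(c1ccccc1)c1ccccc1
Why: Wittig olefination with a stabilised ylide is E-selective, and its neutral conditions should preserve the alpha-stereocentre.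

Step 4
Reactants: 4 (3E,5R)-5-[(tert-butyldimethylsilyl)oxy]hex-3-en-2-one
Product: 5 (4S,5R)-5-[(tert-butyldimethylsilyl)oxy]-4-methyl-2-[(trimethylsilyl)oxy]hex-2-ene (either enol ether geometry)
Conditions: Me2CuLi, Me3SiCl, THF, −78 °C; Et3N, pentane work-up
Reagents that add atoms: lithium dimethylcuprate, [Li+].C[Cu-]C; chlorotrimethylsilane, C[Si](C)(C)Cl
Why: Silyl-chloride-accelerated cuprate 1,4-addition; C4 is set anti to the C5 oxygen by 1,2-induction (modified Felkin–Anh model, C–OSi bond perpendicular to the enone, methyl entering opposite to it), and the enolate is trapped regiospecifically at C3.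

Step 5
Reactants: 5 (4S,5R)-5-[(tert-butyldimethylsilyl)oxy]-4-methyl-2-[(trimethylsilyl)oxy]hex-2-ene
Product: 6 (4S,5R)-5-[(tert-butyldimethylsilyl)oxy]-3-(1-hydroxyethyl)-4-methylhexan-2-one (mixture of diastereomers at the two new centres)
Conditions: CH3CHO, TiCl4, CH2Cl2, −78 °C
Reagents that add atoms: acetaldehyde, CC=O
Why: Mukaiyama aldol addition; the position of the enol ether fixes C–C bond formation at C3 and not at the methyl side, and the two new centres are erased in the next step.

Step 6
Reactants: 6 (4S,5R)-5-[(tert-butyldimethylsilyl)oxy]-3-(1-hydroxyethyl)-4-methylhexan-2-one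
Product: 8 (3E,4S,5R)-5-[(tert-butyldimethylsilyl)oxy]-3-ethylidene-4-methylhexan-2-one, via mesylate 7 (not isolated)
Conditions: MsCl, Et3N, CH2Cl2, 0 °C; then DBU, 0 °C to rt
Reagents that add atoms: none
Why: Mesylation and E1cB elimination through the enolate should give the more stable E enone (methyl trans to acetyl, as in tiglates); C4 is not alpha to the carbonyl group and cannot epimerise.

Step 7
Reactants: 8 (3E,4S,5R)-5-[(tert-butyldimethylsilyl)oxy]-3-ethylidene-4-methylhexan-2-one
Product: 10 (3E,4S,5R)-5-[(tert-butyldimethylsilyl)oxy]-1-diazo-3-ethylidene-4-methylhexan-2-one, via trifluoroacetyl diketone 9 (not isolated)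
Conditions: LiN(SiMe3)2, THF, −78 °C; CF3CO2CH2CF3; then MeSO2N3, Et3N, H2O, MeCN, rt
Reagents that add atoms: methanesulfonyl azide, CS(=O)(=O)N=[N+]=[N-]
Why: Detrifluoroacetylative diazo transfer: the kinetic methyl enolate is trifluoroacetylated, and the activated 1,3-dicarbonyl compound accepts the diazo group and loses the trifluoroacetyl group as the sulfonamide; this is the standard entry to alpha'-diazo enones.

Step 8
Reactants: 11 1-bromo-3,5-dimethoxybenzene
Product: 12 2-bromo-4,6-dimethoxybenzaldehyde
Conditions: POCl3, DMF, 0 to 90 °C; aq. NaOAc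
Reagents that add atoms: N,N-dimethylformamide, CN(C)C=O; water, O
Why: Vilsmeier–Haack formylation para to one methoxy group and ortho to the other; the position between the two methoxy groups is the slower one.

Step 9
Reactants: 12 2-bromo-4,6-dimethoxybenzaldehyde
Product: 13 1-bromo-3,5-dimethoxy-2-methylbenzene
Conditions: Et3SiH, CF3CO2H, CH2Cl2, 0 °C to rt
Reagents that add atoms: none
Why: Ionic hydrogenation: the benzylic cation, stabilised by ortho and para methoxy groups, is reduced twice by the silane to the methyl group, and the aryl bromide is not affected.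

Step 10
Reactants: 13 1-bromo-3,5-dimethoxy-2-methylbenzene; 14 (2S,3S)-2,3-dimethyloxirane
Product: 16 (2S,3S)-3-(3,5-dimethoxy-2-methylphenyl)butan-2-ol, via arylmagnesium bromide 15 (not isolated)
Conditions: Mg, THF, reflux; then CuI (10 mol %), 14, THF, −30 °C to rt; aq. NH4Cl
Reagents that add atoms: none
Why: CuI-catalysed SN2 opening of the epoxide by the Grignard reagent, with inversion at the attacked carbon; both carbons of the C2-symmetric epoxide are equivalent, so a single erythro alcohol forms and the benzylic centre (future C4') is set in its final configuration.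

Step 11
Reactants: 16 (2S,3S)-3-(3,5-dimethoxy-2-methylphenyl)butan-2-ol
Product: 17 (2R,3S)-3-(3,5-dimethoxy-2-methylphenyl)butan-2-yl 4-nitrobenzoate
Conditions: 4-O2NC6H4CO2H, PPh3, i-PrO2CN=NCO2i-Pr, toluene, 0 °C to rt
Reagents that add atoms: 4-nitrobenzoic acid, OC(=O)c1ccc(cc1)[N+](=O)[O-]
Why: Mitsunobu inversion with the acidic 4-nitrobenzoic acid, the variant used for hindered secondary alcohols; SN2 displacement at the carbinol carbon turns erythro into threo and sets the future C3' as R.

Step 12
Reactants: 17 (2R,3S)-3-(3,5-dimethoxy-2-methylphenyl)butan-2-yl 4-nitrobenzoate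
Product: 18 (2R,3S)-3-(3,5-dimethoxy-2-methylphenyl)butan-2-ol
Conditions: K2CO3, MeOH, rt
Reagents that add atoms: none
Why: Base-catalysed transesterification at the acyl carbon; no C–O bond at the stereocentre is broken.

Step 13
Reactants: 18 (2R,3S)-3-(3,5-dimethoxy-2-methylphenyl)butan-2-ol
Product: 20 (3R,4S)-6,8-dimethoxy-3,4,5-trimethylisochroman, via methoxymethyl ether 19 (not isolated)
Conditions: CH2(OMe)2, BF3·OEt2, CH2Cl2, 0 °C to rt
Reagents that add atoms: dimethoxymethane, COCOC
Why: Oxa-Pictet–Spengler reaction: acetal exchange, ionisation to the oxocarbenium ion and six-membered ring closure onto the ortho carbon (future C8a'), which is para and ortho to the methoxy groups; the tether excludes the other free arene position.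

Step 14
Reactants: 20 (3R,4S)-6,8-dimethoxy-3,4,5-trimethylisochroman
Product: 21 (3R,4S)-6,8-dimethoxy-3,4,5-trimethylisochroman-1-one
Conditions: KMnO4, CuSO4·5H2O, CH2Cl2, rt
Reagents that add atoms: potassium permanganate, [K+].[O-][Mn](=O)(=O)=O
Why: Heterogeneous permanganate oxidation of a benzylic ether to the ester (isochroman to isochromanone); the C1' hydrogens are benzylic, alpha to oxygen and ortho/para to methoxy groups, and should react first.

Step 15
Reactants: 21 (3R,4S)-6,8-dimethoxy-3,4,5-trimethylisochroman-1-one
Product: 22 (3R,4S)-7-(bromomethyl)-6,8-dimethoxy-3,4,5-trimethylisochroman-1-one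
Conditions: (CH2O)n, HBr (33 % in AcOH), AcOH, 40 °C
Reagents that add atoms: formaldehyde (as paraformaldehyde), C=O; hydrogen bromide, Br
Why: Blanc-type bromomethylation at C7', the only unsubstituted arene carbon, ortho to both methoxy groups and meta to the carbonyl group; the lactone carbonyl conjugated with both methoxy groups should temper the benzylic bromide.

Step 16
Reactants: 22 (3R,4S)-7-(bromomethyl)-6,8-dimethoxy-3,4,5-trimethylisochroman-1-one; 23 ethoxyethyne
Product: 26 (3R,4S)-7-(3-ethoxyprop-2-yn-1-yl)-6,8-dimethoxy-3,4,5-trimethylisochroman-1-one, via lithium ethoxyacetylide 24 (not isolated), via bromo(ethoxyethynyl)zinc 25 (not isolated)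
Conditions: 23, n-BuLi, THF, −78 °C; ZnBr2, −78 to 0 °C; then 22, PdCl2(DPEphos) (5 mol %; DPEphos = bis[2-(diphenylphosphanyl)phenyl] ether), THF, rt
Reagents that add atoms: none
Why: Negishi coupling of an alkynylzinc halide with a benzylic bromide (sp3–sp); transmetalation to zinc removes the nucleophilicity towards the lactone that the lithium acetylide would have.

Step 17
Reactants: 10 (3E,4S,5R)-5-[(tert-butyldimethylsilyl)oxy]-1-diazo-3-ethylidene-4-methylhexan-2-one; 26 (3R,4S)-7-(3-ethoxyprop-2-yn-1-yl)-6,8-dimethoxy-3,4,5-trimethylisochroman-1-one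
Product: 30 (3R,4S)-7-({4-[(2S,3R)-3-[(tert-butyldimethylsilyl)oxy]butan-2-yl]-6-ethoxy-2-hydroxy-3-methylphenyl}methyl)-6,8-dimethoxy-3,4,5-trimethylisochroman-1-one, via vinylketene 27 (not isolated), via 4-vinylcyclobutenone 28 (not isolated), via dienylketene 29 (not isolated)
Conditions: hν (300 nm, Pyrex), ClCH2CH2Cl, rt (10 in slight excess); then 80 °C
Reagents that add atoms: none
Why: Irradiation expels N2 from 10 and the alkenyl group migrates (photochemical Wolff rearrangement) to give vinylketene 27, with the E-ethylidene unit and the stereo pair untouched. The alkyne carbon of 26 that carries the bridge CH2 (future C7, beta to the ethoxy oxygen and therefore nucleophilic) attacks the ketene carbon (future C6), and the four-membered ring closes between C8 and the ketene alpha carbon (future C8a), a regiospecific [2+2] cycloaddition giving 3-ethoxy-4-vinylcyclobutenone 28. Strain drives the 4π electrocyclic opening of 28 (by light or at 80 °C) to dienylketene 29, whose thermal 6π electrocyclisation forms C5–C6 and closes ring A as a cyclohexadienone that tautomerises to phenol 30. The closest known reaction type is the Danheiser benzannulation in its photochemical Wolff variant, for which 1-alkoxyalkynes are standard partners and give resorcinol monoethers of this pattern. No stereocentre is created: the sp3 ring carbons of 28 and of the dienone are erased on aromatisation, and the side-chain pair is never alpha to a carbonyl or ketene carbon. The step needs regioselectivity in the cycloaddition, secured by the matched polarity of ynol ether and ketene, and chemoselectivity for the alkyne over the lactone and over ketene dimerisation, secured by the absence of free OH groups and the high ketenophilicity of the ynol ether. The E geometry of 10 keeps the ethylidene methyl group away from the ketene, which prevents a [1,5]-hydrogen shift in 27 and leaves the methyl group outside in the 6π closure.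

Step 18
Reactants: 30 (3R,4S)-7-({4-[(2S,3R)-3-[(tert-butyldimethylsilyl)oxy]butan-2-yl]-6-ethoxy-2-hydroxy-3-methylphenyl}methyl)-6,8-dimethoxy-3,4,5-trimethylisochroman-1-one
Product: 31 (3R,4S)-7-({2,6-dihydroxy-4-[(2S,3R)-3-hydroxybutan-2-yl]-3-methylphenyl}methyl)-6,8-dihydroxy-3,4,5-trimethylisochroman-1-one
Conditions: BBr3, CH2Cl2, −78 °C to rt; MeOH, aq. NaHCO3
Reagents that add atoms: none
Why: Lewis acid dealkylation: bromide attacks the O-methyl and O-ethyl carbons of the arene ether–borane adducts and the silyl ether is cleaved as well, while the aryl lactone survives as in demethylations of related dihydroisocoumarins; the carbinol should be held as its borate and released on work-up with retention.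

Step 19
Reactants: 31 (3R,4S)-7-({2,6-dihydroxy-4-[(2S,3R)-3-hydroxybutan-2-yl]-3-methylphenyl}methyl)-6,8-dihydroxy-3,4,5-trimethylisochroman-1-one
Product: 32 dicitrinone G, (3R,4S)-6,8-dihydroxy-7-{[(3R,4S)-6-hydroxy-3,4,5-trimethyl-8-oxo-4,8-dihydro-3H-isochromen-7-yl]methyl}-3,4,5-trimethylisochroman-1-one
Conditions: HC(OEt)3, CF3CO2H, rt; aqueous work-up
Reagents that add atoms: triethyl orthoformate, CCOC(OCC)OCC
Why: Acid-promoted orthoformate formylation at C8a, the only free arene position (para to the C6 and ortho to the C8 hydroxyl), capture by the C3 hydroxyl and loss of ethanol give the quinone methide, the established closing step for citrinin-type ring B; ring C has no free position and the stereocentres are not involved.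

## Compound list

1 | methyl (2R)-2-hydroxypropanoate | C[C@@H](O)C(=O)OC | starting material
2 | methyl (2R)-2-[(tert-butyldimethylsilyl)oxy]propanoate | C[C@@H](O[Si](C)(C)C(C)(C)C)C(=O)OC | intermediate
3 | (2R)-2-[(tert-butyldimethylsilyl)oxy]propanal | C[C@@H](O[Si](C)(C)C(C)(C)C)C=O | intermediate
4 | (3E,5R)-5-[(tert-butyldimethylsilyl)oxy]hex-3-en-2-one | C[C@@H](O[Si](C)(C)C(C)(C)C)/C=C/C(C)=O | intermediate
5 | (4S,5R)-5-[(tert-butyldimethylsilyl)oxy]-4-methyl-2-[(trimethylsilyl)oxy]hex-2-ene | CC(C)(C)[Si](C)(C)O[C@H](C)[C@H](C=C(C)O[Si](C)(C)C)C | intermediate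
6 | (4S,5R)-5-[(tert-butyldimethylsilyl)oxy]-3-(1-hydroxyethyl)-4-methylhexan-2-one (diastereomer mixture) | CC(C)(C)[Si](C)(C)O[C@H](C)[C@H](C(C(C)O)C(C)=O)C | intermediate
7 | (4S,5R)-3-acetyl-5-[(tert-butyldimethylsilyl)oxy]-4-methylhexan-2-yl methanesulfonate (diastereomer mixture) | CC(C)(C)[Si](C)(C)O[C@H](C)[C@H](C(C(C)OS(C)(=O)=O)C(C)=O)C | intermediate
8 | (3E,4S,5R)-5-[(tert-butyldimethylsilyl)oxy]-3-ethylidene-4-methylhexan-2-one | CC(C)(C)[Si](C)(C)O[C@H](C)[C@H](/C(=C\C)C(C)=O)C | intermediate
9 | (5E,6S,7R)-7-[(tert-butyldimethylsilyl)oxy]-5-ethylidene-1,1,1-trifluoro-6-methyloctane-2,4-dione | CC(C)(C)[Si](C)(C)O[C@H](C)[C@H](/C(=C\C)C(=O)CC(=O)C(F)(F)F)C | intermediate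
10 | (3E,4S,5R)-5-[(tert-butyldimethylsilyl)oxy]-1-diazo-3-ethylidene-4-methylhexan-2-one | CC(C)(C)[Si](C)(C)O[C@H](C)[C@H](/C(=C\C)C(=O)C=[N+]=[N-])C | intermediate
11 | 1-bromo-3,5-dimethoxybenzene | COc1cc(Br)cc(OC)c1 | starting material
12 | 2-bromo-4,6-dimethoxybenzaldehyde | COc1cc(Br)c(C=O)c(OC)c1 | intermediate
13 | 1-bromo-3,5-dimethoxy-2-methylbenzene | COc1cc(Br)c(C)c(OC)c1 | intermediate
14 | (2S,3S)-2,3-dimethyloxirane ((2S,3S)-2,3-epoxybutane) | C[C@@H]1O[C@H]1C | starting material
15 | (3,5-dimethoxy-2-methylphenyl)magnesium bromide | COc1cc([Mg]Br)c(C)c(OC)c1 | intermediate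
16 | (2S,3S)-3-(3,5-dimethoxy-2-methylphenyl)butan-2-ol | O[C@@H](C)[C@H](c1cc(OC)cc(OC)c1C)C | intermediate
17 | (2R,3S)-3-(3,5-dimethoxy-2-methylphenyl)butan-2-yl 4-nitrobenzoate | O=C(O[C@H](C)[C@H](c1cc(OC)cc(OC)c1C)C)c1ccc(cc1)[N+](=O)[O-] | intermediate
18 | (2R,3S)-3-(3,5-dimethoxy-2-methylphenyl)butan-2-ol | O[C@H](C)[C@H](c1cc(OC)cc(OC)c1C)C | intermediate
19 | 1,5-dimethoxy-3-[(2S,3R)-3-(methoxymethoxy)butan-2-yl]-2-methylbenzene | COCO[C@H](C)[C@H](c1cc(OC)cc(OC)c1C)C | intermediate
20 | (3R,4S)-6,8-dimethoxy-3,4,5-trimethylisochroman | c1c(OC)c(C)c2c(c1OC)CO[C@H](C)[C@H]2C | intermediate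
21 | (3R,4S)-6,8-dimethoxy-3,4,5-trimethylisochroman-1-one | c1c(OC)c(C)c2c(c1OC)C(=O)O[C@H](C)[C@H]2C | intermediate
22 | (3R,4S)-7-(bromomethyl)-6,8-dimethoxy-3,4,5-trimethylisochroman-1-one | BrCc1c(OC)c(C)c2c(c1OC)C(=O)O[C@H](C)[C@H]2C | intermediate
23 | ethoxyethyne | CCOC#C | starting material
24 | lithium ethoxyacetylide | CCOC#C[Li] | intermediate
25 | bromo(ethoxyethynyl)zinc | CCOC#C[Zn]Br | intermediate
26 | (3R,4S)-7-(3-ethoxyprop-2-yn-1-yl)-6,8-dimethoxy-3,4,5-trimethylisochroman-1-one | CCOC#CCc1c(OC)c(C)c2c(c1OC)C(=O)O[C@H](C)[C@H]2C | intermediate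
27 | (3E)-3-[(2S,3R)-3-[(tert-butyldimethylsilyl)oxy]butan-2-yl]penta-1,3-dien-1-one | CC(C)(C)[Si](C)(C)O[C@H](C)[C@H](/C(=C\C)C=C=O)C | intermediate
28 | 4-[(2E,4S,5R)-5-[(tert-butyldimethylsilyl)oxy]-4-methylhex-2-en-3-yl]-2-{[(3R,4S)-6,8-dimethoxy-3,4,5-trimethyl-1-oxoisochroman-7-yl]methyl}-3-ethoxycyclobut-2-en-1-one (both C4 epimers) | CC(C)(C)[Si](C)(C)O[C@H](C)[C@H](/C(=C\C)C1C(=O)C(Cc2c(OC)c(C)c3c(c2OC)C(=O)O[C@H](C)[C@H]3C)=C1OCC)C | intermediate
29 | (5E)-5-[(2S,3R)-3-[(tert-butyldimethylsilyl)oxy]butan-2-yl]-2-{[(3R,4S)-6,8-dimethoxy-3,4,5-trimethyl-1-oxoisochroman-7-yl]methyl}-3-ethoxyhepta-1,3,5-trien-1-one | CC(C)(C)[Si](C)(C)O[C@H](C)[C@H](/C(=C\C)C=C(OCC)C(Cc1c(OC)c(C)c2c(c1OC)C(=O)O[C@H](C)[C@H]2C)=C=O)C | intermediate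
30 | (3R,4S)-7-({4-[(2S,3R)-3-[(tert-butyldimethylsilyl)oxy]butan-2-yl]-6-ethoxy-2-hydroxy-3-methylphenyl}methyl)-6,8-dimethoxy-3,4,5-trimethylisochroman-1-one | CC(C)(C)[Si](C)(C)O[C@H](C)[C@H](c1cc(OCC)c(Cc2c(OC)c(C)c3c(c2OC)C(=O)O[C@H](C)[C@H]3C)c(O)c1C)C | intermediate
31 | (3R,4S)-7-({2,6-dihydroxy-4-[(2S,3R)-3-hydroxybutan-2-yl]-3-methylphenyl}methyl)-6,8-dihydroxy-3,4,5-trimethylisochroman-1-one | O[C@H](C)[C@H](c1cc(O)c(Cc2c(O)c(C)c3c(c2O)C(=O)O[C@H](C)[C@H]3C)c(O)c1C)C | intermediate
32 | dicitrinone G | CC1=C2C(=CO[C@H](C)[C@H]2C)C(=O)C(Cc2c(O)c(C)c3c(c2O)C(=O)O[C@H](C)[C@H]3C)=C1O | target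

## Step count and least certain steps

Total: 19 steps. Longest linear sequence: 12 steps (steps 8 to 19, from 11); the diazoketone branch has 7 steps (1 to 7).

Step 17 (key step). The most likely failure is loss of the advanced alkyne 26 while vinylketene 27 is consumed in other ways: dimerisation, acylation of the product phenol, a [1,5]-hydrogen shift after photoisomerisation of the enone, or photodegradation and hydrolysis of the ynol ether. Both partners are precious and neither can be used in large excess. Fallback: keep the annulation but move the bridge bond out of it.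
- Diazoketone 10 is irradiated with ethoxyethyne 23 itself under the conditions of step 17. Through 27, the 3-ethoxycyclobutenone F1 and the dienylketene F2, this should give 3-[(2S,3R)-3-silyloxybutan-2-yl]-5-ethoxy-2-methylphenol F3.
- The phenol is protected as its methoxymethyl ether F4 (MOMCl, i-Pr2NEt).
- n-BuLi lithiates the carbon between the two oxygen substituents to give the aryllithium F5, and ZnCl2 gives the arylzinc chloride F6.
- Coupling with benzyl bromide 22 (Pd(PPh3)4, THF) gives the methoxymethyl ether F7 of 30.
- BBr3 as in step 18 cleaves all ethers, and the route is rejoined at 31.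

Step 15. Poor conversion, or cleavage of the chelated C8' methoxy group by HBr, is the likely problem. C7' is crowded by the methyl groups of both methoxy groups, which must twist out of conjugation when it is attacked; a slow reaction also lets the product alkylate unreacted 21. Fallback from 21: electrophilic bromination (NBS, MeCN) to the 7-bromo lactone F8, Stille coupling with (tributylstannyl)methanol (Pd(PPh3)4, dioxane, 100 °C) to the 7-hydroxymethyl lactone F9, and PBr3 to rejoin at 22.

Step 18. Loss of configurational integrity at C3 is the main risk: substitution of the intermediate dibromoborate by bromide, possibly assisted by the neighbouring arene, if the slow ethyl ether cleavage forces long reaction at room temperature. Fallback from 30: n-Bu4NF removes the silyl group to give diol F10; Ac2O, pyridine and DMAP give diacetate F11, whose ester is not converted into a bromide; BBr3 at −78 to 0 °C then cleaves only the three arene ethers to give F12; K2CO3 in MeOH removes the acetates and rejoins at 31.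

Step 14. Over-oxidation at the other benzylic sites (the tertiary C4' hydrogen, the C5' methyl group) or attack on the electron-rich arene may compete with oxidation at C1'. Fallback from 18: bromination ortho to the side chain (NBS) to bromo alcohol F13, then palladium-catalysed carbonylative lactonisation (Pd(OAc)2, Xantphos, CO, Et3N, toluene, 100 °C), rejoining at 21.

Step 11. Elimination to the styrene or incomplete inversion is possible, because the carbinol is flanked by a tertiary benzylic carbon with an ortho-substituted arene. Fallback from Grignard reagent 15 (made from 13): CuI-catalysed opening of meso cis-2,3-epoxybutane gives the racemic threo alcohol F14; lipase resolution (CAL-B, vinyl acetate), expected from the Kazlauskas rule to acylate the R carbinol, gives acetate F15; K2CO3 in MeOH rejoins at 18.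

## Further compounds

F1 | step 17 | 4-[(2E,4S,5R)-5-[(tert-butyldimethylsilyl)oxy]-4-methylhex-2-en-3-yl]-3-ethoxycyclobut-2-en-1-one | CC(C)(C)[Si](C)(C)O[C@H](C)[C@H](/C(=C\C)C1C(=O)C=C1OCC)C
F2 | step 17 | (5E)-5-[(2S,3R)-3-[(tert-butyldimethylsilyl)oxy]butan-2-yl]-3-ethoxyhepta-1,3,5-trien-1-one | CC(C)(C)[Si](C)(C)O[C@H](C)[C@H](/C(=C\C)C=C(OCC)C=C=O)C
F3 | step 17 | 3-[(2S,3R)-3-[(tert-butyldimethylsilyl)oxy]butan-2-yl]-5-ethoxy-2-methylphenol | CC(C)(C)[Si](C)(C)O[C@H](C)[C@H](c1cc(OCC)cc(O)c1C)C
F4 | step 17 | tert-butyl{[(2R,3S)-3-[5-ethoxy-3-(methoxymethoxy)-2-methylphenyl]butan-2-yl]oxy}dimethylsilane | CC(C)(C)[Si](C)(C)O[C@H](C)[C@H](c1cc(OCC)cc(OCOC)c1C)C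
F5 | step 17 | {4-[(2S,3R)-3-[(tert-butyldimethylsilyl)oxy]butan-2-yl]-6-ethoxy-2-(methoxymethoxy)-3-methylphenyl}lithium | CC(C)(C)[Si](C)(C)O[C@H](C)[C@H](c1cc(OCC)c([Li])c(OCOC)c1C)C
F6 | step 17 | {4-[(2S,3R)-3-[(tert-butyldimethylsilyl)oxy]butan-2-yl]-6-ethoxy-2-(methoxymethoxy)-3-methylphenyl}zinc chloride | CC(C)(C)[Si](C)(C)O[C@H](C)[C@H](c1cc(OCC)c([Zn]Cl)c(OCOC)c1C)C
F7 | step 17 | (3R,4S)-7-({4-[(2S,3R)-3-[(tert-butyldimethylsilyl)oxy]butan-2-yl]-6-ethoxy-2-(methoxymethoxy)-3-methylphenyl}methyl)-6,8-dimethoxy-3,4,5-trimethylisochroman-1-one | CC(C)(C)[Si](C)(C)O[C@H](C)[C@H](c1cc(OCC)c(Cc2c(OC)c(C)c3c(c2OC)C(=O)O[C@H](C)[C@H]3C)c(OCOC)c1C)C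
F8 | step 15 | (3R,4S)-7-bromo-6,8-dimethoxy-3,4,5-trimethylisochroman-1-one | Brc1c(OC)c(C)c2c(c1OC)C(=O)O[C@H](C)[C@H]2C
F9 | step 15 | (3R,4S)-7-(hydroxymethyl)-6,8-dimethoxy-3,4,5-trimethylisochroman-1-one | OCc1c(OC)c(C)c2c(c1OC)C(=O)O[C@H](C)[C@H]2C
F10 | step 18 | (3R,4S)-7-({6-ethoxy-2-hydroxy-4-[(2S,3R)-3-hydroxybutan-2-yl]-3-methylphenyl}methyl)-6,8-dimethoxy-3,4,5-trimethylisochroman-1-one | O[C@H](C)[C@H](c1cc(OCC)c(Cc2c(OC)c(C)c3c(c2OC)C(=O)O[C@H](C)[C@H]3C)c(O)c1C)C
F11 | step 18 | (2R,3S)-3-[3-acetoxy-4-{[(3R,4S)-6,8-dimethoxy-3,4,5-trimethyl-1-oxoisochroman-7-yl]methyl}-5-ethoxy-2-methylphenyl]butan-2-yl acetate | CC(=O)O[C@H](C)[C@H](c1cc(OCC)c(Cc2c(OC)c(C)c3c(c2OC)C(=O)O[C@H](C)[C@H]3C)c(OC(C)=O)c1C)C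
F12 | step 18 | (2R,3S)-3-[3-acetoxy-4-{[(3R,4S)-6,8-dihydroxy-3,4,5-trimethyl-1-oxoisochroman-7-yl]methyl}-5-hydroxy-2-methylphenyl]butan-2-yl acetate | CC(=O)O[C@H](C)[C@H](c1cc(O)c(Cc2c(O)c(C)c3c(c2O)C(=O)O[C@H](C)[C@H]3C)c(OC(C)=O)c1C)C
F13 | step 14 | (2R,3S)-3-(2-bromo-3,5-dimethoxy-6-methylphenyl)butan-2-ol | O[C@H](C)[C@H](c1c(Br)c(OC)cc(OC)c1C)C
F14 | step 11 | rac-(2R,3S)-3-(3,5-dimethoxy-2-methylphenyl)butan-2-ol (racemic threo alcohol, relative configuration shown) | O[C@H](C)[C@H](c1cc(OC)cc(OC)c1C)C
F15 | step 11 | (2R,3S)-3-(3,5-dimethoxy-2-methylphenyl)butan-2-yl acetate | CC(=O)O[C@H](C)[C@H](c1cc(OC)cc(OC)c1C)C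
A1 | alternative 1 | 6-{(6R,7R)-7-[(tert-butyldimethylsilyl)oxy]-1-{4-[(2S,3R)-3-[(tert-butyldimethylsilyl)oxy]butan-2-yl]-2,6-dimethoxy-3-methylphenyl}-4,6-dimethyl-3,5-dioxooctan-2-yl}-2,2-dimethyl-4H-1,3-dioxin-4-one | CC1(C)OC(=CC(=O)O1)C(Cc1c(OC)c(C)c(cc1OC)[C@H](C)[C@@H](C)O[Si](C)(C)C(C)(C)C)C(=O)C(C)C(=O)[C@H](C)[C@@H](C)O[Si](C)(C)C(C)(C)C
A2 | alternative 1 | methyl 6-[(2S,3R)-3-[(tert-butyldimethylsilyl)oxy]butan-2-yl]-3-({4-[(2S,3R)-3-[(tert-butyldimethylsilyl)oxy]butan-2-yl]-2,6-dimethoxy-3-methylphenyl}methyl)-2,4-dihydroxy-5-methylbenzoate | CC(C)(C)[Si](C)(C)O[C@H](C)[C@H](c1c(C)c(O)c(Cc2c(OC)c(C)c([C@H](C)[C@@H](C)O[Si](C)(C)C(C)(C)C)cc2OC)c(O)c1C(=O)OC)C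
A3 | alternative 2 | (3E,5S,6R)-6-[(tert-butyldimethylsilyl)oxy]-5-methylhept-3-en-2-one | CC(C)(C)[Si](C)(C)O[C@H](C)[C@H](/C=C/C(C)=O)C
A4 | alternative 2 | dimethyl malonate | COC(=O)CC(=O)OC
A5 | alternative 2 | methyl 6-[(2S,3R)-3-[(tert-butyldimethylsilyl)oxy]butan-2-yl]-2,4-dioxocyclohexane-1-carboxylate (ring epimers and enol forms) | CC(C)(C)[Si](C)(C)O[C@H](C)[C@H](C1CC(=O)CC(=O)C1C(=O)OC)C
A6 | alternative 3 | (2R,3R)-5,7-dimethoxy-2,3,4-trimethyl-2,3-dihydro-1H-inden-1-one | c1c(OC)c(C)c2c(c1OC)C(=O)[C@H](C)[C@H]2C
A7 | alternative 3 | (3R,4S)-6,8-dimethoxy-3,4,5-trimethylisochroman-1-one | c1c(OC)c(C)c2c(c1OC)C(=O)O[C@H](C)[C@H]2C
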